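| flask | free monomer | initiator | remark | time |
|---|---|---|---|---|
| south | 0.016 M | 40 µM | run made earlier |  |
| west | 0.016 M | 60 µM | run made earlier |  |
| south-west | 0.024 M | 80 µM | run made earlier |  |
| teal | 0.016 M | 80 µM |  | 30 min |
| blue | 0.016 M | 80 µM |  | 20 min |

| run | time / min | monomer in chains / % |
|---|---|---|
| south | 1.33 | 7.1 |
| south | 4.00 | 20.2 |
| south | 6.00 | 28.3 |
| south | 10.0 | 41.8 |
| south | 15.0 | 54.4 |
| south | 20.0 | 60.1 |
| south | 25.0 | 66.4 |
| west | 2.00 | 15.9 |
| west | 3.00 | 20.2 |
| west | 4.00 | 28.9 |
| west | 6.00 | 37.7 |
| west | 10.0 | 52.5 |
| west | 15.0 | 64.5 |
| west | 25.0 | 76.1 |
| south-west | 5.00 | 44.1 |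
| south-west | 10.0 | 64.5 |
| south-west | 15.0 | 76.4 |
| south-west | 20.0 | 83.1 |
| south-west | 25.0 | 82.9 |

(standard deviation of a reading: 1 percentage point)

- the average divides the monomer in chains by the number of chains begun, living and dead together
- the numbers in the tables scatter with a standard deviation of 1 percentage point
- the earlier runs do not show the number of chains; that part of a forecast is a guess

- which of the two ends with the longer chains by the average number of monomer units in a chain (chains begun, living or dead) ("neither" if they lie within 10%) (teal / blue / neither)
- average number of monomer units in a chain (chains begun, living or dead) at the end, teal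
- average number of monomer units in a chain (chains begun, living or dead) at the end, blue

Early readings climb steeply and later ones flatten: the south-west run, with the 80 µM of initiator that teal and blue also receive, reads 44.1% at 5.00 min, then 83.1% and 82.9% at 20.0 min and 25.0 min.

I carry the charge ratio, free monomer charged over initiator charged, 200. If each initiator begins one chain, the average length (number-average degree of polymerisation) is this ratio times the fraction of monomer in chains. The south-west run holds 0.024 M of free monomer against 0.016 M in teal and blue, so taking its conversion over is an assumption: I replace the flat end of its readings by their mean, 83.0%, for both flasks, and my own reckoning gives 166 for teal and for blue. The 10% margin corresponds to 8.3 percentage points of conversion, against a scatter of 1 point, so I say neither.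

The forecast says neither, with 172 for teal (145 to 185) and 162 for blue (135 to 175), on the ground “If every initiator starts one chain and there is no transfer”.

The flasks give neither: teal 169, blue 162.

    free monomer + initiator → living end + monomer in chains (k = 7.30 /M/s)
    free monomer + living end → monomer in chains + living end, rate k2*[living end]*[free monomer] (k = 30.0 /M/s)
    monomer in chains + living end → free monomer + living end, rate k3*[living end] as long as [monomer in chains] is above zero (k = 0.0670 /s)
    free monomer + initiator → spent initiator (k = 0.380 /M/s)
    free monomer → uncatalysed product (k = 8.30 × 10⁻⁵ /s)

Teal at 30.0 min holds 80.2% monomer in chains, so the ratio gives 160, but its living ends stand at 7.60 × 10⁻⁵ M, fewer than the 80 µM of initiator charged, and spent initiator holds 3.96 µM; monomer in chains over living ends gives 169. Blue's length moves by 16.2 units at an initiator charge of 70.7 µM or 91.0 µM, with free monomer and time held. With 0.0040 M of free monomer in teal's recipe, the ratio falls to 50.0, and 35.7% monomer in chains makes that 17.9; that flask gives 18.8.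

The readings are simulated on assumed constants; scatter was added.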